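The route rests on disconnecting O1–C8a in the pyranone ring of the 6-hydroxy-7-methoxycoumarin (unprimed) half. C8a lies para to the oxygen on C6, so this aryl C–O bond can be formed by oxidising an isovanillin-derived benzene ring at a C–H position. In one operation, anodic dehydrogenative lactonisation joins the carboxyl oxygen to that carbon, closes the pyranone ring and releases only hydrogen. The precursor is an (E)-2-aryloxy-3-arylacrylic acid, aryl cis to carboxyl. It already carries the umbelliferone ether on the future C3 and an isopropyl ether on the future C6 oxygen. Perkin condensation and sensitised Z-to-E isomerisation lead to it, and boron trichloride then frees the phenol.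

Key step: step 6

Remark: the target has no stereocentre, stereogenic axis or stereogenic double bond and is achiral, so there is no enantiomer to select. The only stereochemical issue in the route is the alkene geometry of the acrylic acid. E means aryl cis to carboxyl here, because the aryloxy oxygen outranks the carboxyl carbon.

Step 1
Reactants: 1 isovanillin (3-hydroxy-4-methoxybenzaldehyde); 2 2-bromopropane
Product: 3 4-methoxy-3-(propan-2-yloxy)benzaldehyde
Conditions: K2CO3, DMF, 70 °C
Reagents that add atoms: none
Why: Williamson ether synthesis, in which the phenoxide displaces bromide in a polar aprotic solvent while aldehyde and methyl ether are inert to carbonate; the isopropyl ether is chosen because it is a strong para donor, has no benzylic C–H to be oxidised later, and shields the adjacent ring carbon.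

Step 2
Reactants: 4 umbelliferone (7-hydroxy-2H-chromen-2-one); 5 tert-butyl bromoacetate
Product: 6 tert-butyl 2-[(2-oxo-2H-chromen-7-yl)oxy]acetate
Conditions: K2CO3, acetone, reflux
Reagents that add atoms: none
Why: Williamson ether synthesis with an activated α-halo ester, in which carbonate in acetone deprotonates only the acidic 7-OH and leaves the lactone closed.

Step 3
Reactants: 6 tert-butyl 2-[(2-oxo-2H-chromen-7-yl)oxy]acetate
Product: 7 2-[(2-oxo-2H-chromen-7-yl)oxy]acetic acid
Conditions: TFA/CH2Cl2 1:1, rt
Reagents that add atoms: none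
Why: Acidolysis of a tert-butyl ester (E1 loss of isobutene), preferred to saponification so that the base-labile coumarin lactone never meets hydroxide.

Step 4
Reactants: 7 2-[(2-oxo-2H-chromen-7-yl)oxy]acetic acid; 3 4-methoxy-3-(propan-2-yloxy)benzaldehyde
Product: 9 (Z)-3-[4-methoxy-3-(propan-2-yloxy)phenyl]-2-[(2-oxo-2H-chromen-7-yl)oxy]prop-2-enoic acid (aryl trans to carboxyl), via acetic 2-[(2-oxo-2H-chromen-7-yl)oxy]acetic anhydride 8 (not isolated)
Conditions: Ac2O, Et3N, 110 °C; then H2O, 80 °C; aq HCl
Reagents that add atoms: none
Why: Perkin condensation in the Oglialoro variant, in which triethylamine enolises mixed anhydride 8, the enolate adds to the non-enolisable aldehyde, and acetylation with E1cB elimination should give mainly the more stable Z acid, the coumarin being stable under conditions by which coumarins are themselves made.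

Step 5
Reactants: 9 (Z)-3-[4-methoxy-3-(propan-2-yloxy)phenyl]-2-[(2-oxo-2H-chromen-7-yl)oxy]prop-2-enoic acid
Product: 10 (E)-3-[4-methoxy-3-(propan-2-yloxy)phenyl]-2-[(2-oxo-2H-chromen-7-yl)oxy]prop-2-enoic acid (aryl cis to carboxyl)
Conditions: fac-Ir(ppy)3 (1 mol %), degassed MeCN (0.01 M), 450 nm LEDs, rt; residual 9 separated and recycled; product kept from light
Reagents that add atoms: none
Why: Triplet-sensitised contra-thermodynamic alkene isomerisation (energy-transfer catalysis) as known for cinnamic acid derivatives, in which the planar styrene chromophore of 9 accepts triplet energy whereas strain between aryl and carboxyl twists 10 out of conjugation so that it accumulates, while a sensitiser whose triplet energy lies below that of a 7-alkoxycoumarin and high dilution should spare the C3'=C4' bond from [2+2] dimerisation.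

Step 6
Reactants: 10 (E)-3-[4-methoxy-3-(propan-2-yloxy)phenyl]-2-[(2-oxo-2H-chromen-7-yl)oxy]prop-2-enoic acid
Product: 11 7-methoxy-3-[(2-oxo-2H-chromen-7-yl)oxy]-6-(propan-2-yloxy)-2H-chromen-2-one
Conditions: undivided cell, graphite felt (+) | Pt (−), constant current (low current density), 2.2 F per mole, n-Bu4NPF6 (0.1 M), 2,6-lutidine (2 equiv), dry CH2Cl2/HFIP 4:1 (0.02 M), Ar, rt
Reagents that add atoms: none
Why: Anodic one-electron oxidation converts the 3,4-dialkoxystyrene unit of 10 into its radical cation, the lutidine-buffered carboxylate held cis to the ring adds to the ring carbon para to the isopropoxy oxygen (future C8a), and a second electron transfer with loss of the ring proton restores the arene, while protons are discharged to hydrogen at platinum at potentials far from those that reduce a coumarin. The closest known reaction type is the anodic dehydrogenative C–H/O–H lactonisation of biaryl-2-carboxylic acids, together with the single-electron-transfer cyclisation of cis-cinnamic acids to coumarins. The one ring formed is closed in a six-membered mode, carboxyl oxygen O1 onto C8a over the tether C2–C3–C4–C4a (6-endo-trig with respect to the C4a–C8a bond), which only the E geometry allows. No stereocentre is created, so no stereocontrol element is needed. Site selectivity among three ring carbons is required: attack at C8a gives a cation that is an oxocarbenium ion of the C6 isopropoxy group, the other ortho carbon is wedged between the side chain and that bulky group, and 5-exo attack at the ipso carbon C4a (para to methoxy) gives a spiro adduct that cannot rearomatise and, with no water or methanol present to take its methyl group, should reopen. Chemoselectivity rests on non-nucleophilic HFIP, which stabilises the radical cation and does not add to the enol-ether carbon C3, and on the product being an aryl ester that is harder to oxidise than the carboxylate, so that charge limited to slightly above 2 F per mole stops at 11.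

Step 7
Reactants: 11 7-methoxy-3-[(2-oxo-2H-chromen-7-yl)oxy]-6-(propan-2-yloxy)-2H-chromen-2-one
Product: 13 6-hydroxy-7-methoxy-3-[(2-oxo-2H-chromen-7-yl)oxy]-2H-chromen-2-one (target), via dichloro({7-methoxy-2-oxo-3-[(2-oxo-2H-chromen-7-yl)oxy]-2H-chromen-6-yl}oxy)borane 12 (not isolated)
Conditions: BCl3 (3 equiv), CH2Cl2, −78 to 0 °C; then H2O
Reagents that add atoms: none
Why: Lewis-acid dealkylation of an aryl isopropyl ether, in which boron binds the ether oxygen and chloride takes the secondary alkyl group through an SN1-like transition state much faster than it attacks a methyl ether with no ortho carbonyl, so the 7-OMe, the vinyl aryl ether and both lactones should remain and water hydrolyses 12 to the phenol.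

Compound list
1 | isovanillin (3-hydroxy-4-methoxybenzaldehyde) | COc1ccc(C=O)cc1O | starting material
2 | 2-bromopropane | CC(C)Br | starting material
3 | 4-methoxy-3-(propan-2-yloxy)benzaldehyde | COc1ccc(C=O)cc1OC(C)C | intermediate
4 | umbelliferone (7-hydroxy-2H-chromen-2-one) | Oc1ccc2ccc(=O)oc2c1 | starting material
5 | tert-butyl bromoacetate | CC(C)(C)OC(=O)CBr | starting material
6 | tert-butyl 2-[(2-oxo-2H-chromen-7-yl)oxy]acetate | CC(C)(C)OC(=O)COc1ccc2ccc(=O)oc2c1 | intermediate
7 | 2-[(2-oxo-2H-chromen-7-yl)oxy]acetic acid | OC(=O)COc1ccc2ccc(=O)oc2c1 | intermediate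
8 | acetic 2-[(2-oxo-2H-chromen-7-yl)oxy]acetic anhydride (not isolated) | CC(=O)OC(=O)COc1ccc2ccc(=O)oc2c1 | intermediate
9 | (Z)-3-[4-methoxy-3-(propan-2-yloxy)phenyl]-2-[(2-oxo-2H-chromen-7-yl)oxy]prop-2-enoic acid | COc1ccc(/C=C(\Oc2ccc3ccc(=O)oc3c2)C(=O)O)cc1OC(C)C | intermediate
10 | (E)-3-[4-methoxy-3-(propan-2-yloxy)phenyl]-2-[(2-oxo-2H-chromen-7-yl)oxy]prop-2-enoic acid | COc1ccc(/C=C(/Oc2ccc3ccc(=O)oc3c2)C(=O)O)cc1OC(C)C | intermediate
11 | 7-methoxy-3-[(2-oxo-2H-chromen-7-yl)oxy]-6-(propan-2-yloxy)-2H-chromen-2-one | COc1cc2oc(=O)c(Oc3ccc4ccc(=O)oc4c3)cc2cc1OC(C)C | intermediate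
12 | dichloro({7-methoxy-2-oxo-3-[(2-oxo-2H-chromen-7-yl)oxy]-2H-chromen-6-yl}oxy)borane (not isolated) | COc1cc2oc(=O)c(Oc3ccc4ccc(=O)oc4c3)cc2cc1OB(Cl)Cl | intermediate
13 | 6-hydroxy-7-methoxy-3-[(2-oxo-2H-chromen-7-yl)oxy]-2H-chromen-2-one | COc1cc2oc(=O)c(Oc3ccc4ccc(=O)oc4c3)cc2cc1O | target

Total step count: 7. Longest linear sequence: 6 (steps 2 to 7, from umbelliferone).

Steps most likely to fail

1. Step 6. The carboxylate may be captured at the ipso carbon para to the methoxy group, followed by loss of methyl or a 1,2-shift. Styrene radical cations may couple at the electrode surface, and the product may be oxidised further. The fallback abandons C–H oxidation and brings the C8a oxygen in with the aldehyde. It sets out from 3 and 7 and comes back at 11.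
 - Electrophilic bromination of 3 (Br2, NaOAc, AcOH), directed para to the isopropoxy group, should give 2-bromo-4-methoxy-5-(propan-2-yloxy)benzaldehyde F1.
 - Copper-catalysed Ullmann-type hydroxylation (CuI, 8-hydroxyquinoline, KOH, DMSO/H2O, 100 °C), helped by the ortho formyl group, should give 2-hydroxy-4-methoxy-5-(propan-2-yloxy)benzaldehyde F2.
 - The Perkin coumarin synthesis of F2 with 7 (Ac2O, Et3N, 120 °C) builds the pyranone by O-acylation and intramolecular condensation. This gives 11 with no question of alkene geometry.

2. Step 5. The photostationary state may be unfavourable, or energy transfer to the 7-alkoxycoumarin may cause [2+2] dimerisation. The fallback sets the geometry in the ground state, in the bond-forming step itself. It sets out from 4 and 3 and comes back at 10.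
 - Diazo transfer (p-acetamidobenzenesulfonyl azide, DBU, MeCN) onto commercial ethyl (diphenoxyphosphoryl)acetate gives ethyl 2-diazo-2-(diphenoxyphosphoryl)acetate F3.
 - Rh2(OAc)4-catalysed O–H insertion of F3 into 4 gives racemic ethyl 2-(diphenoxyphosphoryl)-2-[(2-oxo-2H-chromen-7-yl)oxy]acetate F4.
 - The diaryl phosphonate variant of the Horner–Wadsworth–Emmons reaction with 3 (NaH, THF, −78 °C) follows. Fast, irreversible collapse of the kinetic adduct places the aldehyde residue cis to the ester, so it should give ethyl (E)-3-[4-methoxy-3-(propan-2-yloxy)phenyl]-2-[(2-oxo-2H-chromen-7-yl)oxy]prop-2-enoate F5.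
 - Mild saponification (LiOH, THF/H2O, 0 °C) and acidification give 10.

3. Step 4. The weakly acidic anhydride enolate may add only slowly to an electron-rich aldehyde, so that thermal self-condensation of the anhydride outruns the Perkin reaction. The fallback replaces the thermal one-pot condensation with a stepwise low-temperature aldol and elimination. It sets out from 6 and 3 and comes back at 9.
 - LiHMDS is added to a mixture of 6 and 3 in THF at −78 °C. This should give tert-butyl 3-hydroxy-3-[4-methoxy-3-(propan-2-yloxy)phenyl]-2-[(2-oxo-2H-chromen-7-yl)oxy]propanoate F6 as a racemic mixture of diastereomers.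
 - MsCl and Et3N convert F6 into the mesylate tert-butyl 3-(methanesulfonyloxy)-3-[4-methoxy-3-(propan-2-yloxy)phenyl]-2-[(2-oxo-2H-chromen-7-yl)oxy]propanoate F7, which is not isolated.
 - DBU eliminates F7 (E1cB) to the more stable tert-butyl (Z)-3-[4-methoxy-3-(propan-2-yloxy)phenyl]-2-[(2-oxo-2H-chromen-7-yl)oxy]prop-2-enoate F8.
 - TFA in CH2Cl2 frees 9.

Further compounds
F1 | step 6 | 2-bromo-4-methoxy-5-(propan-2-yloxy)benzaldehyde | COc1cc(Br)c(C=O)cc1OC(C)C
F2 | step 6 | 2-hydroxy-4-methoxy-5-(propan-2-yloxy)benzaldehyde | COc1cc(O)c(C=O)cc1OC(C)C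
F3 | step 5 | ethyl 2-diazo-2-(diphenoxyphosphoryl)acetate | CCOC(=O)C(=[N+]=[N-])P(=O)(Oc1ccccc1)Oc1ccccc1
F4 | step 5 | ethyl 2-(diphenoxyphosphoryl)-2-[(2-oxo-2H-chromen-7-yl)oxy]acetate (racemic) | CCOC(=O)C(Oc1ccc2ccc(=O)oc2c1)P(=O)(Oc1ccccc1)Oc1ccccc1
F5 | step 5 | ethyl (E)-3-[4-methoxy-3-(propan-2-yloxy)phenyl]-2-[(2-oxo-2H-chromen-7-yl)oxy]prop-2-enoate | COc1ccc(/C=C(/Oc2ccc3ccc(=O)oc3c2)C(=O)OCC)cc1OC(C)C
F6 | step 4 | tert-butyl 3-hydroxy-3-[4-methoxy-3-(propan-2-yloxy)phenyl]-2-[(2-oxo-2H-chromen-7-yl)oxy]propanoate (racemic, mixture of diastereomers) | COc1ccc(C(O)C(Oc2ccc3ccc(=O)oc3c2)C(=O)OC(C)(C)C)cc1OC(C)C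
F7 | step 4 | tert-butyl 3-(methanesulfonyloxy)-3-[4-methoxy-3-(propan-2-yloxy)phenyl]-2-[(2-oxo-2H-chromen-7-yl)oxy]propanoate (racemic, mixture of diastereomers, not isolated) | COc1ccc(C(OS(C)(=O)=O)C(Oc2ccc3ccc(=O)oc3c2)C(=O)OC(C)(C)C)cc1OC(C)C
F8 | step 4 | tert-butyl (Z)-3-[4-methoxy-3-(propan-2-yloxy)phenyl]-2-[(2-oxo-2H-chromen-7-yl)oxy]prop-2-enoate | COc1ccc(/C=C(\Oc2ccc3ccc(=O)oc3c2)C(=O)OC(C)(C)C)cc1OC(C)C
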